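The numbers in the tables come from a simulation with constants of no real substance, noise included.

Seconds are the unit we count in, since we want to know how many half-lives of starting complex fit between the feed and the reading.

| flask | starting complex | incoming ligand | remark | time |
|---|---|---|---|---|
| red | 20 mM (fed, over 25 s) | 0.96 equiv | run made earlier |  |
| blue | 20 mM (fed, over 25 s) | 1.7 equiv | run made earlier |  |
| grey | 20 mM (fed, over 25 s) | 2.2 equiv | run made earlier |  |
| midnight | 20 mM (fed, over 25 s) | 1.20 equiv |  | 2.0 min |
| summer | 20 mM (fed, over 25 s) | 2.00 equiv |  | 2.0 min |

| run | time / s | complex with one exchanged / % |
|---|---|---|
| red | 12.0 | 4 |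
| red | 25.0 | 14 |
| red | 40.0 | 22 |
| red | 50.0 | 20 |
| red | 60.0 | 20 |
| blue | 10.0 | 7 |
| blue | 15.0 | 8 |
| blue | 30.0 | 23 |
| blue | 40.0 | 28 |
| blue | 60.0 | 31 |
| grey | 12.0 | 9 |
| grey | 25.0 | 19 |
| grey | 40.0 | 29 |
| grey | 50.0 | 32 |
| grey | 60.0 | 33 |

(standard deviation of a reading: 1.5 percentage points)

- percent here means starting complex units held: one self-condensation product counts as two
- the numbers in the tables scatter by 1.5 percentage points (one standard deviation)
- what may be going on: incoming ligand <-> dormant form; leaving ligand -> by-product carried off; complex with one exchanged + incoming ligand <-> leaving ligand + complex with two exchanged; starting complex + incoming ligand <-> leaving ligand + complex with one exchanged; 2 starting complex -> self-condensation product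
- percentages count the whole charge, also what has not yet gone in

* which of these holds the largest part of the starting complex at the end of midnight (complex with one exchanged / starting complex / complex with two exchanged)
* which of these holds the largest part of the starting complex at the end of summer (complex with one exchanged / starting complex / complex with two exchanged)
* amount of complex with one exchanged at the end of summer, in percent of the starting complex charged

1. In the grey and red runs, complex with one exchanged at 12.0 s stands in the ratio 2.25, and the ligand charges in the ratio 2.29, so within a scatter of 1.5 percentage points we read the first exchange as first order in incoming ligand.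

2. Under a steady feed the early percentage grows as the rate times the squared time over twice the dosing time, so grey's first reading gives a rate of 0.0312 s⁻¹ and a half-life of 22.2 s. Scaled to the ligand charged in summer, this ligand clock, the half-life of starting complex at the charged ligand concentration, is 24.4 s.

3. Grey's starting complex, dated from mid-feed, has at 60.0 s seen twice its clock, which on this reckoning leaves 22.7 %. With 33 % read as complex with one exchanged, some 44.3 % has on this reckoning gone further, so we read grey's flat curve as a relay and not an equilibrium.

4. Summer's clock is slightly longer than grey's, but its reading comes after more clocks. We therefore commit to complex with two exchanged as largest in summer, with complex with one exchanged near 33 %. For summer the clock, run at the charged ligand, leaves 4.72 % of starting complex. Midnight has less ligand than summer, and there we keep starting complex first.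

5. The forecast named starting complex for midnight, starting complex for summer and 37 % for the asked amount, judging that “Draining of leaving ligand seems slow”.

6. Midnight ends with starting complex largest at 39.1 %. Summer ends with complex with two exchanged largest at 42.3 %, and complex with one exchanged at 31.8 %.

    incoming ligand ⇌ dormant form (K = 1.90, k = 0.0430 s⁻¹)
    leaving ligand → by-product carried off (k = 0.0810 s⁻¹)
    complex with one exchanged + incoming ligand ⇌ leaving ligand + complex with two exchanged (K = 0.640, k = 3.00 M⁻¹ s⁻¹)
    starting complex + incoming ligand ⇌ leaving ligand + complex with one exchanged (K = 68.0, k = 1.70 M⁻¹ s⁻¹)
    2 starting complex → self-condensation product (k = 0.0550 M⁻¹ s⁻¹)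

Summer keeps 21.7 % of starting complex against our 4.72 %, and its unbound incoming ligand at the end is 12 % of the charge, or 4.81 mM, beside 11.9 mM of dormant form. With the forward constant of the first exchange, the clock in summer is 10.2 s at the charged ligand, against our 24.4 s, and 84.8 s at that end concentration. The neighbouring flask, the same recipe at 80 mM of starting complex, holds 10.8 mM of unbound ligand at its end, twice summer's, so its clock on the same constant reads 37.8 s, and it ends with 3.46 % of starting complex.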